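**Retrosynthetic overview**
1. Target ⇐ C13 desilylation and diacetylation of a macrocyclic anti-1,3-diol; C1–OH comes from a C3-hydroxyl-directed anti reduction of the C1 enone.
2. Ten-membered carbocycle (second ring, formed last) ⇐ intramolecular Nozaki–Hiyama–Kishi coupling of a C1 aldehyde with a C10 2-iodoalkene.
3. Butenolide (first ring) ⇐ syn-carbocupration of a γ-hydroxy ynoate with the C8–C10/C14 chain, iodine capture, lactonisation, then Stille hydroxymethylation (C13).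
4. C6 carbinol ⇐ catalytic asymmetric alkynylation of a (Z)-enal with methyl propiolate; the (Z)-C4=C5 alkene ⇐ Me2CuLi syn-addition to an ynoate.
5. C3 (first stereocentre) ⇐ ketoreductase-catalysed asymmetric reduction of an achiral silyl ynone made from methyl 3-hydroxypropanoate and ethynyltrimethylsilane.

Assumptions and notation (one line): locants C1–C15 follow germacrane numbering (ring C1–C10, C14 = exocyclic CH2 on C10, C15 = methyl on C4, C11/C12/C13 = butenolide α-carbon, lactone carbonyl and CH2OH, lactone oxygen on C6); TBS = tert-butyldimethylsilyl, TBDPS = tert-butyldiphenylsilyl (TBSO, TBDPSO = the silyloxy groups); the facial sense stated for the ketoreductase and for (S,S)-ProPhenol is the expected one, and the antipodal enzyme variant or ligand is used if a pilot run shows the opposite sense.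

**Route**

Step 1
Reactants: 1 methyl 3-hydroxypropanoate
Product: 2 methyl 3-(TBSO)propanoate
Conditions: TBSCl, imidazole, CH2Cl2, 0 °C → rt
Reagents that add atoms: tert-butyldimethylsilyl chloride, CC(C)(C)[Si](C)(C)Cl
Why: Imidazole-promoted silyl ether formation on the only hydroxyl is clean; no stereocentre is involved.

Step 2
Reactants: 2 methyl 3-(TBSO)propanoate
Product: 3 3-(TBSO)-N-methoxy-N-methylpropanamide
Conditions: MeNH(OMe)·HCl, i-PrMgCl, THF, −20 → 0 °C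
Reagents that add atoms: N,O-dimethylhydroxylamine hydrochloride, CNOC.Cl
Why: Weinreb amide formation by aminolysis of the ester with the magnesium amide proceeds without touching the TBS ether.

Step 3
Reactants: 3 3-(TBSO)-N-methoxy-N-methylpropanamide, 4 ethynyltrimethylsilane
Product: 6 5-(TBSO)-1-(trimethylsilyl)pent-1-yn-3-one, via lithium (trimethylsilyl)acetylide 5 (not isolated)
Conditions: 4, n-BuLi, THF, −78 °C; then 3, −78 → −20 °C; aq. NH4Cl
Reagents that add atoms: none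
Why: Weinreb ketone synthesis, in which the chelated tetrahedral adduct prevents over-addition and collapses to the ynone on work-up, so no racemic carbinol is ever formed.

Step 4
Reactants: 6 5-(TBSO)-1-(trimethylsilyl)pent-1-yn-3-one
Product: 7 (3S)-5-(TBSO)-1-(trimethylsilyl)pent-1-yn-3-ol
Conditions: (S)-selective ketoreductase (KRED, NADPH-dependent), NADP+ (cat.), i-PrOH/phosphate buffer pH 7.0 (15:85), 30 °C
Reagents that add atoms: none
Why: Enzymatic asymmetric carbonyl reduction by a ketoreductase (oxidoreductase of the alcohol dehydrogenase class) delivers hydride to one face of the ynone, distinguishing the slender silylalkynyl arm from the silyloxyethyl arm, and sets C3 as S (the first stereocentre) with i-PrOH recycling the cofactor.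

Step 5
Reactants: 7 (3S)-5-(TBSO)-1-(trimethylsilyl)pent-1-yn-3-ol
Product: 8 (3S)-3,5-bis(TBSO)-1-(trimethylsilyl)pent-1-yne
Conditions: TBSCl, imidazole, DMF, rt
Reagents that add atoms: tert-butyldimethylsilyl chloride, CC(C)(C)[Si](C)(C)Cl
Why: Silyl ether formation protects the propargylic alcohol at oxygen, so C3 is untouched.

Step 6
Reactants: 8 (3S)-3,5-bis(TBSO)-1-(trimethylsilyl)pent-1-yne
Product: 9 (3S)-3,5-bis(TBSO)pent-1-yne
Conditions: K2CO3 (cat.), MeOH, rt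
Reagents that add atoms: none
Why: Base-catalysed protodesilylation cleaves only the C(sp)–Si bond and leaves both TBS ethers intact.

Step 7
Reactants: 9 (3S)-3,5-bis(TBSO)pent-1-yne
Product: 11 methyl (4S)-4,6-bis(TBSO)hex-2-ynoate, via lithium (3S)-3,5-bis(TBSO)pent-1-yn-1-ide 10 (not isolated)
Conditions: n-BuLi, THF, −78 °C; ClCO2Me, −78 → −20 °C; aq. NH4Cl
Reagents that add atoms: methyl chloroformate, COC(=O)Cl
Why: Acetylide C-acylation with a chloroformate gives the ynoate (C6) without disturbing the silyl-protected C3 centre.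

Step 8
Reactants: 11 methyl (4S)-4,6-bis(TBSO)hex-2-ynoate
Product: 12 methyl (2Z,4S)-4,6-bis(TBSO)-3-methylhex-2-enoate
Conditions: Me2CuLi (CuI, 2 MeLi), THF, −78 °C; MeOH then aq. NH4Cl, −78 °C
Reagents that add atoms: lithium dimethylcuprate, [Li+].C[Cu-]C
Why: Syn-carbocupration (Gilman conjugate addition) followed by protonation with retention at −78 °C places methyl and hydrogen cis, so the ester and C3 end up cis (Z).

Step 9
Reactants: 12 methyl (2Z,4S)-4,6-bis(TBSO)-3-methylhex-2-enoate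
Product: 13 (2Z,4S)-4,6-bis(TBSO)-3-methylhex-2-en-1-ol
Conditions: i-Bu2AlH, CH2Cl2, −78 °C; aq. potassium sodium tartrate
Reagents that add atoms: none
Why: 1,2-Reduction of the enoate with i-Bu2AlH gives the allylic alcohol with the Z geometry retained.

Step 10
Reactants: 13 (2Z,4S)-4,6-bis(TBSO)-3-methylhex-2-en-1-ol
Product: 14 (2Z,4S)-4,6-bis(TBSO)-3-methylhex-2-enal
Conditions: MnO2, CH2Cl2, rt
Reagents that add atoms: none
Why: Neutral heterogeneous allylic oxidation with MnO2 gives the (Z)-enal without Z/E isomerisation, and it is used at once.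

Step 11
Reactants: 14 (2Z,4S)-4,6-bis(TBSO)-3-methylhex-2-enal, 15 methyl propiolate
Product: 17 methyl (4R,5Z,7S)-7,9-bis(TBSO)-4-hydroxy-6-methylnon-5-en-2-ynoate, via methyl 3-(methylzincio)prop-2-ynoate 16 (not isolated)
Conditions: 15, Me2Zn, (S,S)-ProPhenol (20 mol%), toluene, 4 °C; aq. NH4Cl
Reagents that add atoms: none
Why: Trost catalytic asymmetric alkynylation, in which the dinuclear zinc–ProPhenol catalyst (from Me2Zn and the ligand) delivers the zinc alkynide to one face of the enal and sets C6 as R under catalyst control, the remote C3 centre having little influence.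

Step 12
Reactants: 17 methyl (4R,5Z,7S)-7,9-bis(TBSO)-4-hydroxy-6-methylnon-5-en-2-ynoate, 18 (4-bromobut-1-ynyl)trimethylsilane
Product: 22 (5R)-5-[(1Z,3S)-3,5-bis(TBSO)-2-methylpent-1-enyl]-3-iodo-4-[4-(trimethylsilyl)but-3-ynyl]furan-2(5H)-one, via [4-(trimethylsilyl)but-3-ynyl]magnesium bromide 19 (not isolated), via bromomagnesium bis[4-(trimethylsilyl)but-3-ynyl]cuprate 20 (not isolated), via iodo hydroxy ester 21 (not isolated)
Conditions: 18, Mg, THF, rt; CuI, −40 °C; 17, −78 °C; I2, −78 → 0 °C; aq. NH4Cl/Na2S2O3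
Reagents that add atoms: iodine, II
Why: Syn-carbocupration of the ynoate puts the C8–C10/C14 chain on C7 cis to copper, iodinolysis with retention gives the alkenyl iodide whose ester is cis to the C6 alkoxide, and lactonisation closes the butenolide (first ring) without touching C6 or C3.

Step 13
Reactants: 22 (5R)-5-[(1Z,3S)-3,5-bis(TBSO)-2-methylpent-1-enyl]-3-iodo-4-[4-(trimethylsilyl)but-3-ynyl]furan-2(5H)-one
Product: 23 (5R)-5-[(1Z,3S)-3,5-bis(TBSO)-2-methylpent-1-enyl]-3-(hydroxymethyl)-4-[4-(trimethylsilyl)but-3-ynyl]furan-2(5H)-one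
Conditions: Bu3SnCH2OH, Pd(PPh3)4 (10 mol%), 1,4-dioxane, 80 °C
Reagents that add atoms: (tributylstannyl)methanol, CCCC[Sn](CCCC)(CCCC)CO
Why: Stille cross-coupling (Kosugi hydroxymethylation) of the electron-poor alkenyl iodide installs C13 under neutral conditions that spare the base-sensitive C6–H.

Step 14
Reactants: 23 (5R)-5-[(1Z,3S)-3,5-bis(TBSO)-2-methylpent-1-enyl]-3-(hydroxymethyl)-4-[4-(trimethylsilyl)but-3-ynyl]furan-2(5H)-one
Product: 24 (5R)-5-[(1Z,3S)-3,5-bis(TBSO)-2-methylpent-1-enyl]-3-[(TBDPSO)methyl]-4-[4-(trimethylsilyl)but-3-ynyl]furan-2(5H)-one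
Conditions: TBDPSCl, imidazole, CH2Cl2, 0 °C → rt
Reagents that add atoms: tert-butyl(chloro)diphenylsilane, CC(C)(C)[Si](Cl)(c1ccccc1)c1ccccc1
Why: Silyl ether formation on the only free hydroxyl gives a C13 protecting group that outlasts both later TBS removals.

Step 15
Reactants: 24 (5R)-5-[(1Z,3S)-3,5-bis(TBSO)-2-methylpent-1-enyl]-3-[(TBDPSO)methyl]-4-[4-(trimethylsilyl)but-3-ynyl]furan-2(5H)-one
Product: 25 (5R)-5-[(1Z,3S)-3,5-bis(TBSO)-2-methylpent-1-enyl]-3-[(TBDPSO)methyl]-4-(but-3-ynyl)furan-2(5H)-one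
Conditions: AgNO3 (10 mol%), CH2Cl2/MeOH/H2O, rt
Reagents that add atoms: none
Why: AgNO3-catalysed protodesilylation cleaves only the alkynyl C–Si bond under near-neutral conditions, avoiding base at the epimerisable C6.

Step 16
Reactants: 25 (5R)-5-[(1Z,3S)-3,5-bis(TBSO)-2-methylpent-1-enyl]-3-[(TBDPSO)methyl]-4-(but-3-ynyl)furan-2(5H)-one
Product: 27 (5R)-5-[(1Z,3S)-3,5-bis(TBSO)-2-methylpent-1-enyl]-3-[(TBDPSO)methyl]-4-(3-iodobut-3-enyl)furan-2(5H)-one, via alkenylborane 26 (not isolated)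
Conditions: B-iodo-9-BBN, pentane/CH2Cl2, −20 °C; AcOH, 0 °C; aq. NaHCO3
Reagents that add atoms: B-iodo-9-borabicyclo[3.3.1]nonane, IB1C2CCCC1CCC2
Why: Haloboration (Markovnikov syn-iodoboration of the terminal alkyne, boron on the terminal carbon) followed by protodeboronation with AcOH gives the 2-iodo-1-alkene at C10.

Step 17
Reactants: 27 (5R)-5-[(1Z,3S)-3,5-bis(TBSO)-2-methylpent-1-enyl]-3-[(TBDPSO)methyl]-4-(3-iodobut-3-enyl)furan-2(5H)-one
Product: 28 (5R)-5-[(1Z,3S)-3-(TBSO)-5-hydroxy-2-methylpent-1-enyl]-3-[(TBDPSO)methyl]-4-(3-iodobut-3-enyl)furan-2(5H)-one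
Conditions: HF·pyridine, pyridine, THF, 0 °C
Reagents that add atoms: none
Why: Buffered fluoride desilylation is fastest at the unhindered primary TBS ether, so the secondary allylic TBS and the TBDPS ether survive.

Step 18
Reactants: 28 (5R)-5-[(1Z,3S)-3-(TBSO)-5-hydroxy-2-methylpent-1-enyl]-3-[(TBDPSO)methyl]-4-(3-iodobut-3-enyl)furan-2(5H)-one
Product: 29 (3S,4Z)-3-(TBSO)-5-[(2R)-4-[(TBDPSO)methyl]-3-(3-iodobut-3-enyl)-5-oxo-2,5-dihydrofuran-2-yl]-4-methylpent-4-enal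
Conditions: Dess–Martin periodinane, pyridine, CH2Cl2, 0 °C → rt
Reagents that add atoms: none
Why: Dess–Martin oxidation gives the β-silyloxy aldehyde under buffered non-basic conditions that avoid β-elimination, and it is used crude.

Step 19
Reactants: 29 (3S,4Z)-3-(TBSO)-5-[(2R)-4-[(TBDPSO)methyl]-3-(3-iodobut-3-enyl)-5-oxo-2,5-dihydrofuran-2-yl]-4-methylpent-4-enal
Product: 30 (3S,4Z,6R)-3-(TBSO)-13-(TBDPSO)-1-hydroxygermacra-4,7(11),10(14)-trien-12,6-olide (C1 epimers)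
Conditions: CrCl2 (10 equiv), NiCl2 (5 mol%), degassed DMSO/THF, 0.002 M, slow addition, rt
Reagents that add atoms: none
Why: Intramolecular Nozaki–Hiyama–Kishi reaction, in which zerovalent nickel inserts into the C–I bond, the alkenyl group passes to trivalent chromium and adds chemoselectively to the aldehyde, closes the ten-membered ring at C1–C10 (second ring) under high dilution; C1 forms as an epimer mixture that converges in steps 20–22.

Step 20
Reactants: 30 (3S,4Z,6R)-3-(TBSO)-13-(TBDPSO)-1-hydroxygermacra-4,7(11),10(14)-trien-12,6-olide (C1 epimers)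
Product: 31 (3S,4Z,6R)-3-(TBSO)-13-(TBDPSO)-1-oxogermacra-4,7(11),10(14)-trien-12,6-olide
Conditions: Dess–Martin periodinane, pyridine, CH2Cl2, 0 °C
Reagents that add atoms: none
Why: Dess–Martin oxidation of the allylic alcohol converts both C1 epimers into the single α-methylene ketone.

Step 21
Reactants: 31 (3S,4Z,6R)-3-(TBSO)-13-(TBDPSO)-1-oxogermacra-4,7(11),10(14)-trien-12,6-olide
Product: 32 (3S,4Z,6R)-13-(TBDPSO)-3-hydroxy-1-oxogermacra-4,7(11),10(14)-trien-12,6-olide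
Conditions: HF·pyridine, THF, 0 °C → rt
Reagents that add atoms: none
Why: Acidic fluoride desilylation removes the secondary TBS ether while the more robust TBDPS ether stays, and the non-basic medium avoids β-elimination of the β-oxygenated ketone.

Step 22
Reactants: 32 (3S,4Z,6R)-13-(TBDPSO)-3-hydroxy-1-oxogermacra-4,7(11),10(14)-trien-12,6-olide
Product: 33 (1S,3S,4Z,6R)-13-(TBDPSO)-1,3-dihydroxygermacra-4,7(11),10(14)-trien-12,6-olide
Conditions: Me4NBH(OAc)3, MeCN/AcOH (1:1), −30 °C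
Reagents that add atoms: none
Why: Evans–Saksena hydroxyl-directed reduction, in which the C3 hydroxyl binds boron and delivers hydride intramolecularly through a chair-like six-membered transition state, gives the 1,3-anti diol by 1,2-reduction and so sets C1 as S.

Step 23
Reactants: 33 (1S,3S,4Z,6R)-13-(TBDPSO)-1,3-dihydroxygermacra-4,7(11),10(14)-trien-12,6-olide
Product: 34 (1S,3S,4Z,6R)-1,3-diacetoxy-13-(TBDPSO)germacra-4,7(11),10(14)-trien-12,6-olide
Conditions: Ac2O, pyridine, DMAP (cat.), CH2Cl2, 0 °C → rt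
Reagents that add atoms: acetic anhydride, CC(=O)OC(C)=O
Why: DMAP-catalysed O-acylation esterifies both secondary allylic alcohols with retention at C1 and C3.

Step 24
Reactants: 34 (1S,3S,4Z,6R)-1,3-diacetoxy-13-(TBDPSO)germacra-4,7(11),10(14)-trien-12,6-olide
Product: 35 (1S,3S,4Z,6R)-1,3-diacetoxy-13-hydroxygermacra-4,7(11),10(14)-trien-12,6-olide (target)
Conditions: HF·pyridine, THF, 0 °C → rt
Reagents that add atoms: none
Why: Fluoride-mediated silyl ether cleavage frees the C13 alcohol under acidic conditions in which the two acetates neither hydrolyse nor migrate.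

**Compound list**
1 | methyl 3-hydroxypropanoate | COC(=O)CCO | starting material
2 | methyl 3-(TBSO)propanoate | COC(=O)CCO[Si](C)(C)C(C)(C)C | intermediate
3 | 3-(TBSO)-N-methoxy-N-methylpropanamide | CON(C)C(=O)CCO[Si](C)(C)C(C)(C)C | intermediate
4 | ethynyltrimethylsilane | C#C[Si](C)(C)C | starting material
5 | lithium (trimethylsilyl)acetylide (not isolated) | [Li]C#C[Si](C)(C)C | intermediate
6 | 5-(TBSO)-1-(trimethylsilyl)pent-1-yn-3-one | C[Si](C)(C)C#CC(=O)CCO[Si](C)(C)C(C)(C)C | intermediate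
7 | (3S)-5-(TBSO)-1-(trimethylsilyl)pent-1-yn-3-ol | C[Si](C)(C)C#C[C@@H](O)CCO[Si](C)(C)C(C)(C)C | intermediate
8 | (3S)-3,5-bis(TBSO)-1-(trimethylsilyl)pent-1-yne | C[Si](C)(C)C#C[C@@H](O[Si](C)(C)C(C)(C)C)CCO[Si](C)(C)C(C)(C)C | intermediate
9 | (3S)-3,5-bis(TBSO)pent-1-yne | C#C[C@@H](O[Si](C)(C)C(C)(C)C)CCO[Si](C)(C)C(C)(C)C | intermediate
10 | lithium (3S)-3,5-bis(TBSO)pent-1-yn-1-ide (not isolated) | [Li]C#C[C@@H](O[Si](C)(C)C(C)(C)C)CCO[Si](C)(C)C(C)(C)C | intermediate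
11 | methyl (4S)-4,6-bis(TBSO)hex-2-ynoate | COC(=O)C#C[C@@H](O[Si](C)(C)C(C)(C)C)CCO[Si](C)(C)C(C)(C)C | intermediate
12 | methyl (2Z,4S)-4,6-bis(TBSO)-3-methylhex-2-enoate | COC(=O)/C=C(/C)[C@@H](O[Si](C)(C)C(C)(C)C)CCO[Si](C)(C)C(C)(C)C | intermediate
13 | (2Z,4S)-4,6-bis(TBSO)-3-methylhex-2-en-1-ol | OC/C=C(/C)[C@@H](O[Si](C)(C)C(C)(C)C)CCO[Si](C)(C)C(C)(C)C | intermediate
14 | (2Z,4S)-4,6-bis(TBSO)-3-methylhex-2-enal | O=C/C=C(/C)[C@@H](O[Si](C)(C)C(C)(C)C)CCO[Si](C)(C)C(C)(C)C | intermediate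
15 | methyl propiolate | C#CC(=O)OC | starting material
16 | methyl 3-(methylzincio)prop-2-ynoate, MeZnC≡CCO2Me (not isolated) | COC(=O)C#C[Zn]C | intermediate
17 | methyl (4R,5Z,7S)-7,9-bis(TBSO)-4-hydroxy-6-methylnon-5-en-2-ynoate | COC(=O)C#C[C@H](O)/C=C(/C)[C@@H](O[Si](C)(C)C(C)(C)C)CCO[Si](C)(C)C(C)(C)C | intermediate
18 | (4-bromobut-1-ynyl)trimethylsilane | C[Si](C)(C)C#CCCBr | starting material
19 | [4-(trimethylsilyl)but-3-ynyl]magnesium bromide (not isolated) | C[Si](C)(C)C#CCC[Mg]Br | intermediate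
20 | bromomagnesium bis[4-(trimethylsilyl)but-3-ynyl]cuprate, (Me3SiC≡CCH2CH2)2CuMgBr (not isolated) | C[Si](C)(C)C#CCC[Cu-]CCC#C[Si](C)(C)C.[Mg+]Br | intermediate
21 | methyl (2E,4R,5Z,7S)-7,9-bis(TBSO)-4-hydroxy-2-iodo-6-methyl-3-[4-(trimethylsilyl)but-3-ynyl]nona-2,5-dienoate (iodo hydroxy ester, not isolated) | COC(=O)/C(I)=C(/CCC#C[Si](C)(C)C)[C@H](O)/C=C(/C)[C@@H](O[Si](C)(C)C(C)(C)C)CCO[Si](C)(C)C(C)(C)C | intermediate
22 | (5R)-5-[(1Z,3S)-3,5-bis(TBSO)-2-methylpent-1-enyl]-3-iodo-4-[4-(trimethylsilyl)but-3-ynyl]furan-2(5H)-one | O=C1O[C@H](/C=C(/C)[C@@H](O[Si](C)(C)C(C)(C)C)CCO[Si](C)(C)C(C)(C)C)C(CCC#C[Si](C)(C)C)=C1I | intermediate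
23 | (5R)-5-[(1Z,3S)-3,5-bis(TBSO)-2-methylpent-1-enyl]-3-(hydroxymethyl)-4-[4-(trimethylsilyl)but-3-ynyl]furan-2(5H)-one | O=C1O[C@H](/C=C(/C)[C@@H](O[Si](C)(C)C(C)(C)C)CCO[Si](C)(C)C(C)(C)C)C(CCC#C[Si](C)(C)C)=C1CO | intermediate
24 | (5R)-5-[(1Z,3S)-3,5-bis(TBSO)-2-methylpent-1-enyl]-3-[(TBDPSO)methyl]-4-[4-(trimethylsilyl)but-3-ynyl]furan-2(5H)-one | O=C1O[C@H](/C=C(/C)[C@@H](O[Si](C)(C)C(C)(C)C)CCO[Si](C)(C)C(C)(C)C)C(CCC#C[Si](C)(C)C)=C1CO[Si](c2ccccc2)(c3ccccc3)C(C)(C)C | intermediate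
25 | (5R)-5-[(1Z,3S)-3,5-bis(TBSO)-2-methylpent-1-enyl]-3-[(TBDPSO)methyl]-4-(but-3-ynyl)furan-2(5H)-one | O=C1O[C@H](/C=C(/C)[C@@H](O[Si](C)(C)C(C)(C)C)CCO[Si](C)(C)C(C)(C)C)C(CCC#C)=C1CO[Si](c2ccccc2)(c3ccccc3)C(C)(C)C | intermediate
26 | (5R)-4-[(3Z)-4-(9-borabicyclo[3.3.1]nonan-9-yl)-3-iodobut-3-enyl]-5-[(1Z,3S)-3,5-bis(TBSO)-2-methylpent-1-enyl]-3-[(TBDPSO)methyl]furan-2(5H)-one (alkenylborane, not isolated) | O=C1O[C@H](/C=C(/C)[C@@H](O[Si](C)(C)C(C)(C)C)CCO[Si](C)(C)C(C)(C)C)C(CC/C(I)=C/B2C3CCCC2CCC3)=C1CO[Si](c4ccccc4)(c5ccccc5)C(C)(C)C | intermediate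
27 | (5R)-5-[(1Z,3S)-3,5-bis(TBSO)-2-methylpent-1-enyl]-3-[(TBDPSO)methyl]-4-(3-iodobut-3-enyl)furan-2(5H)-one | O=C1O[C@H](/C=C(/C)[C@@H](O[Si](C)(C)C(C)(C)C)CCO[Si](C)(C)C(C)(C)C)C(CCC(I)=C)=C1CO[Si](c2ccccc2)(c3ccccc3)C(C)(C)C | intermediate
28 | (5R)-5-[(1Z,3S)-3-(TBSO)-5-hydroxy-2-methylpent-1-enyl]-3-[(TBDPSO)methyl]-4-(3-iodobut-3-enyl)furan-2(5H)-one | O=C1O[C@H](/C=C(/C)[C@@H](O[Si](C)(C)C(C)(C)C)CCO)C(CCC(I)=C)=C1CO[Si](c2ccccc2)(c3ccccc3)C(C)(C)C | intermediate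
29 | (3S,4Z)-3-(TBSO)-5-[(2R)-4-[(TBDPSO)methyl]-3-(3-iodobut-3-enyl)-5-oxo-2,5-dihydrofuran-2-yl]-4-methylpent-4-enal | O=C1O[C@H](/C=C(/C)[C@@H](O[Si](C)(C)C(C)(C)C)CC=O)C(CCC(I)=C)=C1CO[Si](c2ccccc2)(c3ccccc3)C(C)(C)C | intermediate
30 | (3S,4Z,6R)-3-(TBSO)-13-(TBDPSO)-1-hydroxygermacra-4,7(11),10(14)-trien-12,6-olide, mixture of C1 epimers | C=C1CCC2=C(CO[Si](c3ccccc3)(c4ccccc4)C(C)(C)C)C(=O)O[C@@H]2/C=C(/C)[C@@H](O[Si](C)(C)C(C)(C)C)CC1O | intermediate
31 | (3S,4Z,6R)-3-(TBSO)-13-(TBDPSO)-1-oxogermacra-4,7(11),10(14)-trien-12,6-olide | C=C1CCC2=C(CO[Si](c3ccccc3)(c4ccccc4)C(C)(C)C)C(=O)O[C@@H]2/C=C(/C)[C@@H](O[Si](C)(C)C(C)(C)C)CC1=O | intermediate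
32 | (3S,4Z,6R)-13-(TBDPSO)-3-hydroxy-1-oxogermacra-4,7(11),10(14)-trien-12,6-olide | C=C1CCC2=C(CO[Si](c3ccccc3)(c4ccccc4)C(C)(C)C)C(=O)O[C@@H]2/C=C(/C)[C@@H](O)CC1=O | intermediate
33 | (1S,3S,4Z,6R)-13-(TBDPSO)-1,3-dihydroxygermacra-4,7(11),10(14)-trien-12,6-olide | C=C1CCC2=C(CO[Si](c3ccccc3)(c4ccccc4)C(C)(C)C)C(=O)O[C@@H]2/C=C(/C)[C@@H](O)C[C@@H]1O | intermediate
34 | (1S,3S,4Z,6R)-1,3-diacetoxy-13-(TBDPSO)germacra-4,7(11),10(14)-trien-12,6-olide | C=C1CCC2=C(CO[Si](c3ccccc3)(c4ccccc4)C(C)(C)C)C(=O)O[C@@H]2/C=C(/C)[C@@H](OC(C)=O)C[C@@H]1OC(C)=O | intermediate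
35 | (1S,3S,4Z,6R)-1,3-diacetoxy-13-hydroxygermacra-4,7(11),10(14)-trien-12,6-olide (CNP0398389.3) | C=C1CCC2=C(CO)C(=O)O[C@@H]2/C=C(/C)[C@@H](OC(C)=O)C[C@@H]1OC(C)=O | target

**Step count and risk**

Total step count: 24. Longest linear sequence: 24 steps (1 → 35); compounds 4, 15 and 18 are bought and enter directly.

The three steps most likely to fail are 12, 16 and 19.

Step 12 risks incomplete iodine capture of the hindered alkenylcopper or loss of alkene geometry through the allenolate. The fallback sets out from 17 and comes back at 23. Cuprate 20 is added as before, but the alkenylcopper is captured at −78 °C with monomeric formaldehyde (cracked paraformaldehyde) in a tandem conjugate addition–aldol reaction instead of halogen capture and cross-coupling. This gives methyl (2Z,4R,5Z,7S)-7,9-bis(TBSO)-4-hydroxy-2-(hydroxymethyl)-6-methyl-3-[4-(trimethylsilyl)but-3-ynyl]nona-2,5-dienoate F1, which lactonises on work-up to 23. Only the isomer with the ester cis to the C6 hydroxyl can close, so any geometric leakage is removed by chromatography, and the Stille step is bypassed.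

Step 16 risks Lewis-acid damage to the silyl ethers or the lactone by the B–I reagent. The fallback sets out from 25 and comes back at 27. It replaces haloboration by stannylmetalation: Piers stannylcupration with Me3SnCu·SMe2 (from Me3SnLi and CuBr·SMe2) in THF with MeOH as in-situ proton source at −63 °C puts tin on the internal alkyne carbon and gives (5R)-5-[(1Z,3S)-3,5-bis(TBSO)-2-methylpent-1-enyl]-3-[(TBDPSO)methyl]-4-[3-(trimethylstannyl)but-3-enyl]furan-2(5H)-one F2. Iododestannylation with I2 in CH2Cl2 at 0 °C then gives 27 under non-acidic conditions.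

Step 19 risks oligomerisation or protodeiodination instead of closure of the strained ten-membered ring. The fallback sets out from 25 and comes back at 30, avoiding the alkenyl iodide altogether.
- Buffered HF·pyridine/pyridine removes the primary TBS group to give (5R)-4-(but-3-ynyl)-5-[(1Z,3S)-3-(TBSO)-5-hydroxy-2-methylpent-1-enyl]-3-[(TBDPSO)methyl]furan-2(5H)-one F3.
- Dess–Martin oxidation gives (3S,4Z)-5-[(2R)-3-(but-3-ynyl)-4-[(TBDPSO)methyl]-5-oxo-2,5-dihydrofuran-2-yl]-3-(TBSO)-4-methylpent-4-enal F4.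
- A nickel-catalysed reductive alkyne–aldehyde macrocyclisation follows (Ni(COD)2 as zerovalent nickel source, the bulky carbene 1,3-bis(2,6-diisopropylphenyl)imidazol-2-ylidene to steer C–C bond formation to the internal alkyne carbon, Et3SiH, THF, syringe-pump addition). It gives (3S,4Z,6R)-3-(TBSO)-13-(TBDPSO)-1-(triethylsilyloxy)germacra-4,7(11),10(14)-trien-12,6-olide F5 as C1 epimers.
- PPTS in MeOH cleaves the triethylsilyl ether selectively and returns to 30.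

Further compounds
F1 | step 12 | methyl (2Z,4R,5Z,7S)-7,9-bis(TBSO)-4-hydroxy-2-(hydroxymethyl)-6-methyl-3-[4-(trimethylsilyl)but-3-ynyl]nona-2,5-dienoate | COC(=O)/C(CO)=C(/CCC#C[Si](C)(C)C)[C@H](O)/C=C(/C)[C@@H](O[Si](C)(C)C(C)(C)C)CCO[Si](C)(C)C(C)(C)C
F2 | step 16 | (5R)-5-[(1Z,3S)-3,5-bis(TBSO)-2-methylpent-1-enyl]-3-[(TBDPSO)methyl]-4-[3-(trimethylstannyl)but-3-enyl]furan-2(5H)-one | O=C1O[C@H](/C=C(/C)[C@@H](O[Si](C)(C)C(C)(C)C)CCO[Si](C)(C)C(C)(C)C)C(CCC(=C)[Sn](C)(C)C)=C1CO[Si](c2ccccc2)(c3ccccc3)C(C)(C)C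
F3 | step 19 | (5R)-4-(but-3-ynyl)-5-[(1Z,3S)-3-(TBSO)-5-hydroxy-2-methylpent-1-enyl]-3-[(TBDPSO)methyl]furan-2(5H)-one | O=C1O[C@H](/C=C(/C)[C@@H](O[Si](C)(C)C(C)(C)C)CCO)C(CCC#C)=C1CO[Si](c2ccccc2)(c3ccccc3)C(C)(C)C
F4 | step 19 | (3S,4Z)-5-[(2R)-3-(but-3-ynyl)-4-[(TBDPSO)methyl]-5-oxo-2,5-dihydrofuran-2-yl]-3-(TBSO)-4-methylpent-4-enal | O=C1O[C@H](/C=C(/C)[C@@H](O[Si](C)(C)C(C)(C)C)CC=O)C(CCC#C)=C1CO[Si](c2ccccc2)(c3ccccc3)C(C)(C)C
F5 | step 19 | (3S,4Z,6R)-3-(TBSO)-13-(TBDPSO)-1-(triethylsilyloxy)germacra-4,7(11),10(14)-trien-12,6-olide, C1 epimers | C=C1CCC2=C(CO[Si](c3ccccc3)(c4ccccc4)C(C)(C)C)C(=O)O[C@@H]2/C=C(/C)[C@@H](O[Si](C)(C)C(C)(C)C)CC1O[Si](CC)(CC)CC
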